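The constants give the direct step from substrate to target 0.0038 /min at 25 °C, and I wanted to know how much target stood at the end of two flasks that differ in temperature.

    substrate → open intermediate (k1 = 0.019 /min, Ea1 = 98.0 kJ/mol)
    substrate → side product (k2 = 0.0029 /min, Ea2 = 98.0 kJ/mol)
    substrate → target (k3 = 0.0038 /min, Ea3 = 92.0 kJ/mol)
    open intermediate → side product (k4 = 4.0 × 10⁻⁴ /min, Ea4 = 98.0 kJ/mol)
    capture agent + open intermediate → trapped intermediate (k5 = 0.045 /M/min, Ea5 = 62.0 kJ/mol)
    (constants at 25 °C)

- eta: substrate 0.11 M; capture agent 5.50 mM; temperature 50 °C; time 1.5 h
- epsilon: substrate 0.11 M; capture agent 5.50 mM; temperature 25 °C; time 1.5 h

- which flask leads in amount of target, in percent of the substrate charged ("all alike" within 1.5 percentage points) (eta / epsilon / all alike)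
- how much target is there at the end, in percent of the substrate charged: eta
- how much target is there at the end, in percent of the substrate charged: epsilon

- the constants hold at 25 °C; other temperatures follow from the activation energies

I reckoned epsilon first and built it up one step at a time, using two numbers at each stage: the count of substrate lifetimes and the share of lost substrate that becomes target. With the step to target alone, epsilon held 0.342 lifetimes, which put c(target) at 29.0% of the substrate charged. Adding the step to open intermediate, 5.00 times as fast and so faster than the step to target, raised the count to 2.05 and cut the share to 16.7%, so c(target) fell to 14.5%. Adding the direct step to side product gave 2.31 lifetimes, this count being the sum of the constants leaving substrate multiplied by the time. The share, or selectivity, became 14.8%, and the share times the consumed fraction gave 13.3%. The remaining two steps have open intermediate, not substrate, on their left, so count and share kept their values.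

For eta, heating sped the two competing substrate steps by a factor of 21 and the step to target by the smaller factor of 18. The share therefore dropped to 12.6%, while the count rose to 48.0, so I took nearly all of the substrate as consumed and reckoned 12.6%. My gap of 0.70 percentage points was less than the margin of 1.5 points, so I expected neither flask to lead.

The forecast said all alike, with 12.6% for eta and 13.3% for epsilon, reasoning that “its yield is just step 3's share of substrate loss (about 15% at 25 °C, about 12.6% at 50 °C because its activation energy is lower) times the fraction of substrate consumed”.

The flasks gave 12.6% in eta and 13.3% in epsilon, which counts as all alike. The neighbour of eta charged with 0.022 M of capture agent held 14.9% of trapped intermediate and still 12.6% of target, and the capture step made no difference to target in eta. Ten times the time took the epsilon count to 23.1 lifetimes, so I reckoned nearly all of the substrate as consumed and c(target) at 14.8%, and the epsilon flask left until 15.0 h held 14.8% of target.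

(The numbers come from no measurement; the rest is arithmetic.)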